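**Plan**
- Retrosynthesis: the E-propenyl group is traced back to a benzylic carbinol and the C7 methoxy group to a C7 silyl group. Then C3a–C7a, C4–C5 and C6–C7 are cut together, followed by O1–C7a (O-alkynylation) and C2–C3 (carbonyl addition).
- Enabling feature: rings A and B share the C3a–C7a bond, and O1–C2–C3, which carries both stereocentres, is a three-atom tether between an ynol ether alkyne (C7a≡C7) and a terminal alkyne (C3a≡C4). The precursor is therefore a 1,6-diyne.
- Forward order: the aryl aldehyde and a chiral allenylzinc join C2–C3; O-alkynylation adds C7a–C7; one ruthenium-catalysed [2+2+2] step with a protected pentynol closes ring B (C3a–C7a) and then ring A (C4–C5, C6–C7). Si to I to OMe at C7, deprotection and dehydration finish the route.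
- Stereochemistry: C3 comes from (R)-4-(trimethylsilyl)but-3-yn-2-ol by chirality transfer through the allenylzinc; C2 comes from the anti preference of its cyclic addition to the aldehyde. Both are spectators afterwards, and the E-alkene is set under thermodynamic control.
- Silicon bookkeeping: the alkyne C–H is carried as C–SiMe3 until the ynol ether terminus bears the slower-cleaving SiEt3 group, which then steers the cycloaddition and marks C7 for oxygenation.

Key step: step 7

Remark: pent-1-yn-3-ol is used as the racemate because its carbinol centre is erased in step 11, so 14 to 17 are mixtures of two epimers at that centre; benzofuran numbering is used for all ring atoms.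

**Step 1**
Reactants: 1 3-hydroxy-4,5-dimethoxybenzaldehyde
Product: 2 3-(methoxymethoxy)-4,5-dimethoxybenzaldehyde
Conditions: MOMCl, iPr2NEt, CH2Cl2, 0 °C to rt
Reagents that add atoms: chloromethyl methyl ether, COCCl
Why: Williamson-type O-alkylation of the phenol gives an acetal that should survive organozinc, hydride, organolithium, carbonate and copper alkoxide conditions and is removed only by acid.

**Step 2**
Reactants: 3 (R)-4-(trimethylsilyl)but-3-yn-2-ol
Product: 4 (R)-4-(trimethylsilyl)but-3-yn-2-yl methanesulfonate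
Conditions: MsCl, Et3N, CH2Cl2, −78 to 0 °C
Reagents that add atoms: methanesulfonyl chloride, CS(=O)(=O)Cl
Why: O-sulfonylation leaves the carbinol configuration untouched and installs the leaving group for the palladium step.

**Step 3**
Reactants: 4 (R)-4-(trimethylsilyl)but-3-yn-2-yl methanesulfonate; 2 3-(methoxymethoxy)-4,5-dimethoxybenzaldehyde
Product: 6 (1S,2S)-1-[3-(methoxymethoxy)-4,5-dimethoxyphenyl]-2-methyl-4-(trimethylsilyl)but-3-yn-1-ol, via ethyl[(P)-1-(trimethylsilyl)buta-1,2-dien-1-yl]zinc 5 (not isolated)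
Conditions: Pd(OAc)2 (5 mol%), PPh3 (5 mol%), Et2Zn (3 equiv), THF, −78 to −20 °C; aq. NH4Cl
Reagents that add atoms: none
Why: Palladium-catalysed propargyl-to-allenyl umpolung followed by SE2′ carbonyl propargylation: zerovalent palladium displaces the mesylate anti in an SN2′ sense, Et2Zn takes over the allenyl group with retention, and the allenylzinc adds to 2 through a cyclic six-membered transition state, so the methyl-bearing centre forms with net inversion relative to 4 (2S) and the carbinol centre (1S) follows from the anti preference of that transition state, in which the aryl group avoids the allenyl methyl group.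

**Step 4**
Reactants: 6 (1S,2S)-1-[3-(methoxymethoxy)-4,5-dimethoxyphenyl]-2-methyl-4-(trimethylsilyl)but-3-yn-1-ol; 7 trichloroethylene
Product: 10 triethyl({[(1S,2S)-1-[3-(methoxymethoxy)-4,5-dimethoxyphenyl]-2-methyl-4-(trimethylsilyl)but-3-yn-1-yl]oxy}ethynyl)silane, via the E-1,2-dichlorovinyl ether 8 (not isolated), via the lithium alkoxyacetylide 9 (not isolated)
Conditions: KH, THF, 0 °C; Cl2C=CHCl, −50 °C to rt; n-BuLi (2.5 equiv), −78 to −40 °C; Et3SiCl, −78 to 0 °C
Reagents that add atoms: chlorotriethylsilane, CC[Si](Cl)(CC)CC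
Why: O-alkynylation by the trichloroethylene route, established for secondary benzylic alcohols: the potassium alkoxide adds to dichloroacetylene formed in situ, n-BuLi effects dehydrochlorination and chlorine–lithium exchange, and Et3SiCl caps the acetylide, with the carbinol C–O bond and both stereocentres untouched; the other alkyne is kept as C–SiMe3 because a free C–H would be lithiated and silylated as well.

**Step 5**
Reactants: 10 triethyl({[(1S,2S)-1-[3-(methoxymethoxy)-4,5-dimethoxyphenyl]-2-methyl-4-(trimethylsilyl)but-3-yn-1-yl]oxy}ethynyl)silane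
Product: 11 triethyl({[(1S,2S)-1-[3-(methoxymethoxy)-4,5-dimethoxyphenyl]-2-methylbut-3-yn-1-yl]oxy}ethynyl)silane
Conditions: K2CO3 (0.2 equiv), MeOH/THF, 0 °C
Reagents that add atoms: none
Why: Base-mediated protodesilylation of an alkynylsilane: methoxide attacks the unhindered SiMe3 group much faster than SiEt3, the same steric discrimination used to unmask trimethylsilyl alkynes beside triethylsilyl alkynes, and ynol ethers are stable to base.

**Step 6**
Reactants: 12 pent-1-yn-3-ol (racemic)
Product: 13 tert-butyldimethyl(pent-1-yn-3-yloxy)silane (racemic)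
Conditions: TBSCl, imidazole, DMF, rt
Reagents that add atoms: tert-butyl(chloro)dimethylsilane, CC(C)(C)[Si](C)(C)Cl
Why: Standard O-silylation of a secondary alcohol gives a bulky ether that masks the future propenyl group and adds steric bias to the alkyne.

**Step 7**
Reactants: 11 triethyl({[(1S,2S)-1-[3-(methoxymethoxy)-4,5-dimethoxyphenyl]-2-methylbut-3-yn-1-yl]oxy}ethynyl)silane; 13 tert-butyldimethyl(pent-1-yn-3-yloxy)silane
Product: 14 (2S,3S)-5-[1-(tert-butyldimethylsilyloxy)propyl]-2-[3-(methoxymethoxy)-4,5-dimethoxyphenyl]-3-methyl-7-(triethylsilyl)-2,3-dihydro-1-benzofuran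
Conditions: Cp*RuCl(cod) (10 mol%), 13 (3 equiv), ClCH2CH2Cl, rt, slow addition of 11
Reagents that add atoms: none
Why: Proposed new method: the Cp*RuCl fragment (divalent ruthenium) should bind both alkynes of 11 and couple them oxidatively to a ruthenacyclopentadiene with biscarbenoid character, which forms C3a–C7a and closes ring B as the five-membered ring spanned by the O1–C2–C3 tether; alkyne 13 then adds at the unsubstituted C4 terminus and reductive elimination forms C4–C5 and C6–C7, closing ring A as the new benzene ring. The closest known reaction types are the Cp*RuCl(cod)-catalysed [2+2+2] cycloaddition of unsymmetrical 1,6-diynes with terminal alkynes and the RhCl(PPh3)3-catalysed cyclotrimerisation of ynamide-tethered diynes to indolines; a tether that is an ynol ether has not been shown, although alkoxy(silyl)alkynes are known partners in cobalt-mediated cyclotrimerisation. No stereocentre is formed, and C2 and C3 sit on the tether away from the reacting carbons, so the 2S,3S configuration should pass through unchanged. The step needs the substituent of 13 at C5 and not at C6: the silyloxypropyl-bearing carbon should bond to the unhindered C4 and the CH end to the SiEt3-bearing C7, the meta orientation this catalyst gives with diynes substituted at one terminus, here reinforced by the size of both groups. Chemoselectivity against homotrimerisation of 13 rests on chelating coordination of the diyne and on slow addition of 11 to an excess of 13, and room temperature keeps the benzylic ynol ether below the onset of sigmatropic or retro-ene decay.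

**Step 8**
Reactants: 14 (2S,3S)-5-[1-(tert-butyldimethylsilyloxy)propyl]-2-[3-(methoxymethoxy)-4,5-dimethoxyphenyl]-3-methyl-7-(triethylsilyl)-2,3-dihydro-1-benzofuran
Product: 15 (2S,3S)-5-[1-(tert-butyldimethylsilyloxy)propyl]-7-iodo-2-[3-(methoxymethoxy)-4,5-dimethoxyphenyl]-3-methyl-2,3-dihydro-1-benzofuran
Conditions: ICl (1.05 equiv), CH2Cl2, −78 to −40 °C; aq. Na2S2O3
Reagents that add atoms: iodine monochloride, ClI
Why: Ipso-iododesilylation (electrophilic aromatic substitution at the silicon-bearing carbon): attack at C7 is activated by the ortho ring oxygen and by β-silicon stabilisation of the arenium ion, which should make it faster than C–H iodination of the pendant ring at low temperature with one equivalent of reagent.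

**Step 9**
Reactants: 15 (2S,3S)-5-[1-(tert-butyldimethylsilyloxy)propyl]-7-iodo-2-[3-(methoxymethoxy)-4,5-dimethoxyphenyl]-3-methyl-2,3-dihydro-1-benzofuran
Product: 16 (2S,3S)-5-[1-(tert-butyldimethylsilyloxy)propyl]-7-methoxy-2-[3-(methoxymethoxy)-4,5-dimethoxyphenyl]-3-methyl-2,3-dihydro-1-benzofuran
Conditions: CuI (10 mol%), 3,4,7,8-tetramethyl-1,10-phenanthroline (20 mol%), Cs2CO3, MeOH/toluene, 80 °C
Reagents that add atoms: methanol, CO
Why: Ullmann-type copper-catalysed C–O coupling of an aryl iodide with methanol tolerates an ortho alkoxy group, and the carbonate base leaves the silyl ether, the acetal and both benzylic stereocentres alone.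

**Step 10**
Reactants: 16 (2S,3S)-5-[1-(tert-butyldimethylsilyloxy)propyl]-7-methoxy-2-[3-(methoxymethoxy)-4,5-dimethoxyphenyl]-3-methyl-2,3-dihydro-1-benzofuran
Product: 17 5-[(2S,3S)-5-(1-hydroxypropyl)-7-methoxy-3-methyl-2,3-dihydro-1-benzofuran-2-yl]-2,3-dimethoxyphenol
Conditions: 3 M aq. HCl, THF, 40 °C
Reagents that add atoms: none
Why: Acid hydrolysis cleaves the methoxymethyl acetal and the benzylic silyl ether in one operation, and because the trans-dihydrobenzofuran is the thermodynamically preferred isomer, transient ionisation at C2 should not erode the configuration.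

**Step 11**
Reactants: 17 5-[(2S,3S)-5-(1-hydroxypropyl)-7-methoxy-3-methyl-2,3-dihydro-1-benzofuran-2-yl]-2,3-dimethoxyphenol
Product: 18 2,3-dimethoxy-5-[(2S,3S)-7-methoxy-3-methyl-5-[(E)-prop-1-en-1-yl]-2,3-dihydro-1-benzofuran-2-yl]phenol
Conditions: p-TsOH·H2O (5 mol%), toluene, 70 °C, dilute
Reagents that add atoms: none
Why: Acid-catalysed E1 dehydration of the benzylic alcohol, whose cation is stabilised by the para ring oxygen, should give the conjugated and thermodynamically favoured E-propenyl group without touching C2 or C3.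

**Compound list**
1 | 3-hydroxy-4,5-dimethoxybenzaldehyde | O=Cc1cc(O)c(OC)c(OC)c1 | starting material
2 | 3-(methoxymethoxy)-4,5-dimethoxybenzaldehyde | O=Cc1cc(OCOC)c(OC)c(OC)c1 | intermediate
3 | (R)-4-(trimethylsilyl)but-3-yn-2-ol | C[C@@H](O)C#C[Si](C)(C)C | starting material
4 | (R)-4-(trimethylsilyl)but-3-yn-2-yl methanesulfonate | C[C@@H](OS(C)(=O)=O)C#C[Si](C)(C)C | intermediate
5 | ethyl[(P)-1-(trimethylsilyl)buta-1,2-dien-1-yl]zinc (formed in situ) | CC[Zn]C([Si](C)(C)C)=[C@@]=C([H])C | intermediate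
6 | (1S,2S)-1-[3-(methoxymethoxy)-4,5-dimethoxyphenyl]-2-methyl-4-(trimethylsilyl)but-3-yn-1-ol | C[Si](C)(C)C#C[C@H](C)[C@@H](c1cc(OCOC)c(OC)c(OC)c1)O | intermediate
7 | trichloroethylene | ClC=C(Cl)Cl | starting material
8 | {(3S,4S)-4-{[(E)-1,2-dichloroethenyl]oxy}-4-[3-(methoxymethoxy)-4,5-dimethoxyphenyl]-3-methylbut-1-yn-1-yl}trimethylsilane (formed in situ) | C[Si](C)(C)C#C[C@H](C)[C@@H](c1cc(OCOC)c(OC)c(OC)c1)O/C(Cl)=C\Cl | intermediate
9 | lithium 2-{[(1S,2S)-1-[3-(methoxymethoxy)-4,5-dimethoxyphenyl]-2-methyl-4-(trimethylsilyl)but-3-yn-1-yl]oxy}ethynide (formed in situ) | C[Si](C)(C)C#C[C@H](C)[C@@H](c1cc(OCOC)c(OC)c(OC)c1)OC#C[Li] | intermediate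
10 | triethyl({[(1S,2S)-1-[3-(methoxymethoxy)-4,5-dimethoxyphenyl]-2-methyl-4-(trimethylsilyl)but-3-yn-1-yl]oxy}ethynyl)silane | C[Si](C)(C)C#C[C@H](C)[C@@H](c1cc(OCOC)c(OC)c(OC)c1)OC#C[Si](CC)(CC)CC | intermediate
11 | triethyl({[(1S,2S)-1-[3-(methoxymethoxy)-4,5-dimethoxyphenyl]-2-methylbut-3-yn-1-yl]oxy}ethynyl)silane | C#C[C@H](C)[C@@H](c1cc(OCOC)c(OC)c(OC)c1)OC#C[Si](CC)(CC)CC | intermediate
12 | pent-1-yn-3-ol (racemic) | CCC(O)C#C | starting material
13 | tert-butyldimethyl(pent-1-yn-3-yloxy)silane (racemic) | CCC(O[Si](C)(C)C(C)(C)C)C#C | intermediate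
14 | (2S,3S)-5-[1-(tert-butyldimethylsilyloxy)propyl]-2-[3-(methoxymethoxy)-4,5-dimethoxyphenyl]-3-methyl-7-(triethylsilyl)-2,3-dihydro-1-benzofuran (both epimers at the silyloxy carbon) | CCC(O[Si](C)(C)C(C)(C)C)c1cc([Si](CC)(CC)CC)c2c(c1)[C@H](C)[C@@H](c1cc(OCOC)c(OC)c(OC)c1)O2 | intermediate
15 | (2S,3S)-5-[1-(tert-butyldimethylsilyloxy)propyl]-7-iodo-2-[3-(methoxymethoxy)-4,5-dimethoxyphenyl]-3-methyl-2,3-dihydro-1-benzofuran (both epimers at the silyloxy carbon) | CCC(O[Si](C)(C)C(C)(C)C)c1cc(I)c2c(c1)[C@H](C)[C@@H](c1cc(OCOC)c(OC)c(OC)c1)O2 | intermediate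
16 | (2S,3S)-5-[1-(tert-butyldimethylsilyloxy)propyl]-7-methoxy-2-[3-(methoxymethoxy)-4,5-dimethoxyphenyl]-3-methyl-2,3-dihydro-1-benzofuran (both epimers at the silyloxy carbon) | CCC(O[Si](C)(C)C(C)(C)C)c1cc(OC)c2c(c1)[C@H](C)[C@@H](c1cc(OCOC)c(OC)c(OC)c1)O2 | intermediate
17 | 5-[(2S,3S)-5-(1-hydroxypropyl)-7-methoxy-3-methyl-2,3-dihydro-1-benzofuran-2-yl]-2,3-dimethoxyphenol (both epimers at the carbinol carbon) | CCC(O)c1cc(OC)c2c(c1)[C@H](C)[C@@H](c1cc(O)c(OC)c(OC)c1)O2 | intermediate
18 | 2,3-dimethoxy-5-[(2S,3S)-7-methoxy-3-methyl-5-[(E)-prop-1-en-1-yl]-2,3-dihydro-1-benzofuran-2-yl]phenol | C/C=C/c1cc(OC)c2c(c1)[C@H](C)[C@@H](c1cc(O)c(OC)c(OC)c1)O2 | target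

**Step count**
Total: 11 steps. Longest linear sequence: 9 steps (1, 3, 4, 5, 7, 8, 9, 10, 11 from aldehyde 1; the same length from alcohol 3 through step 2).

**Steps most likely to fail**

Step 7 (Proposed new method). The electron-rich ynol ether may be destroyed at the metal by hydration or by sigmatropic or retro-ene fragmentation before the two alkynes couple. The hindered silylated terminus may also slow metallacycle formation until homotrimerisation of 13 dominates, or the monoalkyne may insert in the opposite orientation. The fallback uses known chemistry, sets out from aldehyde 2 and returns at 17.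
- EtMgBr adds to 2 to give 1-[3-(methoxymethoxy)-4,5-dimethoxyphenyl]propan-1-ol F1, which MnO2 oxidises to 1-[3-(methoxymethoxy)-4,5-dimethoxyphenyl]propan-1-one F2.
- Ring A is taken ready-made from purchased 3-bromo-4-hydroxy-5-methoxybenzaldehyde F3. Excess EtMgBr gives 2-bromo-4-(1-hydroxypropyl)-6-methoxyphenol F4, and MOMCl with iPr2NEt gives 1-bromo-3-methoxy-2-(methoxymethoxy)-5-[1-(methoxymethoxy)propyl]benzene F5.
- Palladium-catalysed α-arylation of F2 with F5 (Pd(OAc)2, XPhos, NaOtBu, toluene, 80 °C) should give the racemic, readily enolised ketone 2-{3-methoxy-2-(methoxymethoxy)-5-[1-(methoxymethoxy)propyl]phenyl}-1-[3-(methoxymethoxy)-4,5-dimethoxyphenyl]propan-1-one F6.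
- Asymmetric transfer hydrogenation under dynamic kinetic resolution (RuCl(p-cymene)[(S,S)-TsDPEN], HCO2H/Et3N) is expected to give (1S,2S)-2-{3-methoxy-2-(methoxymethoxy)-5-[1-(methoxymethoxy)propyl]phenyl}-1-[3-(methoxymethoxy)-4,5-dimethoxyphenyl]propan-1-ol F7.
- Aqueous HCl in THF then removes the three acetals, and the liberated phenol captures the benzylic cation trans to the C3 methyl group. Ring B closes through O1–C2 and 17 is reached, from which step 11 follows.

Step 4. The potassium alkoxide may take the SiMe3 group from the alkyne of a second molecule before it is trapped, and the benzylic ynol ether may decay by sigmatropic rearrangement while the mixture warms. The fallback avoids a free alkoxide, sets out from 6 and returns at 10.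
- Formylation with formic acetic anhydride and pyridine gives (1S,2S)-1-[3-(methoxymethoxy)-4,5-dimethoxyphenyl]-2-methyl-4-(trimethylsilyl)but-3-yn-1-yl formate F8.
- Wittig-type dichloromethylenation of the formate carbonyl (PPh3, CCl4, THF, 60 °C) gives {(3S,4S)-4-[(2,2-dichloroethenyl)oxy]-4-[3-(methoxymethoxy)-4,5-dimethoxyphenyl]-3-methylbut-1-yn-1-yl}trimethylsilane F9.
- n-BuLi at −78 °C converts F9 into the lithium alkoxyacetylide 9, which Et3SiCl caps to give 10.

Step 8. Iodination of C–H positions on the trialkoxyphenyl ring may compete with ipso attack at C7, and HCl formed from traces of moisture may cleave the acetal or the benzylic silyl ether. The fallback uses no electrophilic halogen, sets out from 14 and returns at 16.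
- Base-catalysed protodesilylation (KOSiMe3, wet DMSO, 60 °C) gives (2S,3S)-5-[1-(tert-butyldimethylsilyloxy)propyl]-2-[3-(methoxymethoxy)-4,5-dimethoxyphenyl]-3-methyl-2,3-dihydro-1-benzofuran F10.
- Iridium-catalysed C–H borylation ([Ir(OMe)(cod)]2, 4,4′-di-tert-butyl-2,2′-bipyridine, B2pin2, THF, 70 °C) should go to C7, the only ring C–H without a flanking carbon substituent. This gives (2S,3S)-5-[1-(tert-butyldimethylsilyloxy)propyl]-2-[3-(methoxymethoxy)-4,5-dimethoxyphenyl]-3-methyl-7-(4,4,5,5-tetramethyl-1,3,2-dioxaborolan-2-yl)-2,3-dihydro-1-benzofuran F11.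
- NaBO3·4H2O oxidises it to (2S,3S)-5-[1-(tert-butyldimethylsilyloxy)propyl]-2-[3-(methoxymethoxy)-4,5-dimethoxyphenyl]-3-methyl-2,3-dihydro-1-benzofuran-7-ol F12, and MeI with K2CO3 in acetone gives 16.

**Further compounds**
F1 | step 7 | 1-[3-(methoxymethoxy)-4,5-dimethoxyphenyl]propan-1-ol (racemic) | CCC(O)c1cc(OCOC)c(OC)c(OC)c1
F2 | step 7 | 1-[3-(methoxymethoxy)-4,5-dimethoxyphenyl]propan-1-one | CCC(=O)c1cc(OCOC)c(OC)c(OC)c1
F3 | step 7 | 3-bromo-4-hydroxy-5-methoxybenzaldehyde (purchased) | O=Cc1cc(Br)c(O)c(OC)c1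
F4 | step 7 | 2-bromo-4-(1-hydroxypropyl)-6-methoxyphenol (racemic) | CCC(O)c1cc(Br)c(O)c(OC)c1
F5 | step 7 | 1-bromo-3-methoxy-2-(methoxymethoxy)-5-[1-(methoxymethoxy)propyl]benzene (racemic) | CCC(OCOC)c1cc(Br)c(OCOC)c(OC)c1
F6 | step 7 | 2-{3-methoxy-2-(methoxymethoxy)-5-[1-(methoxymethoxy)propyl]phenyl}-1-[3-(methoxymethoxy)-4,5-dimethoxyphenyl]propan-1-one (stereoisomer mixture) | CCC(OCOC)c1cc(OC)c(OCOC)c(c1)C(C)C(=O)c1cc(OCOC)c(OC)c(OC)c1
F7 | step 7 | (1S,2S)-2-{3-methoxy-2-(methoxymethoxy)-5-[1-(methoxymethoxy)propyl]phenyl}-1-[3-(methoxymethoxy)-4,5-dimethoxyphenyl]propan-1-ol (both epimers at the side-chain carbon) | CCC(OCOC)c1cc(OC)c(OCOC)c(c1)[C@H](C)[C@@H](c1cc(OCOC)c(OC)c(OC)c1)O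
F8 | step 4 | (1S,2S)-1-[3-(methoxymethoxy)-4,5-dimethoxyphenyl]-2-methyl-4-(trimethylsilyl)but-3-yn-1-yl formate | C[Si](C)(C)C#C[C@H](C)[C@@H](c1cc(OCOC)c(OC)c(OC)c1)OC=O
F9 | step 4 | {(3S,4S)-4-[(2,2-dichloroethenyl)oxy]-4-[3-(methoxymethoxy)-4,5-dimethoxyphenyl]-3-methylbut-1-yn-1-yl}trimethylsilane | C[Si](C)(C)C#C[C@H](C)[C@@H](c1cc(OCOC)c(OC)c(OC)c1)OC=C(Cl)Cl
F10 | step 8 | (2S,3S)-5-[1-(tert-butyldimethylsilyloxy)propyl]-2-[3-(methoxymethoxy)-4,5-dimethoxyphenyl]-3-methyl-2,3-dihydro-1-benzofuran | CCC(O[Si](C)(C)C(C)(C)C)c1ccc2c(c1)[C@H](C)[C@@H](c1cc(OCOC)c(OC)c(OC)c1)O2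
F11 | step 8 | (2S,3S)-5-[1-(tert-butyldimethylsilyloxy)propyl]-2-[3-(methoxymethoxy)-4,5-dimethoxyphenyl]-3-methyl-7-(4,4,5,5-tetramethyl-1,3,2-dioxaborolan-2-yl)-2,3-dihydro-1-benzofuran | CCC(O[Si](C)(C)C(C)(C)C)c1cc(B3OC(C)(C)C(C)(C)O3)c2c(c1)[C@H](C)[C@@H](c1cc(OCOC)c(OC)c(OC)c1)O2
F12 | step 8 | (2S,3S)-5-[1-(tert-butyldimethylsilyloxy)propyl]-2-[3-(methoxymethoxy)-4,5-dimethoxyphenyl]-3-methyl-2,3-dihydro-1-benzofuran-7-ol | CCC(O[Si](C)(C)C(C)(C)C)c1cc(O)c2c(c1)[C@H](C)[C@@H](c1cc(OCOC)c(OC)c(OC)c1)O2
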